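## Structural features

The target is a trans-2,3-diaryl-2,3-dihydro-1-benzofuran. Ring A carries O1 at C7a, a free hydroxyl at C4 and a 2-(4-hydroxyphenyl)ethyl chain at C6, and is fused to the five-membered ring O1–C2–C3–C3a–C7a. C2 bears a 4-hydroxyphenyl group and C3 a 3,5-dihydroxyphenyl group; the two adjacent stereocentres are both S, which places the aryl groups trans. C2 is a benzylic ether carbon that cannot be corrected once set, whereas C3 relaxes to the trans arrangement under the influence of C2 whenever it carries a carbonyl group. Before the O1–C2 bond exists, ring A is a 2,5-disubstituted resorcinol with two equivalent oxygens, so the route must decide which of them becomes O1. The fragile points are the C2–O1 bond (a para-oxygenated benzylic aryl ether that ionises with strong acids), five oxidation-prone phenols, and C3 when it stands next to an acceptor. The real difficulty is absolute control of C2, the attachment of two different meta-dioxygenated rings without confusing their patterns, and the release of five phenols without opening the dihydrofuran. The key step exploits the C3 aryl group: it is a resorcinol substituted only at its 5-position, so its carbons map onto the four-carbon chain of a methyl ynone plus two malonate carbons, the ketone oxygen and one ester carbonyl oxygen become the two hydroxyls, and the alkyne carbon bound to C3 becomes the ring carbon attached to C3.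

## Logic of the disconnections

25 to 23. Two aryl–O–CH2 bonds, the ester O–CH2 bond and the aryl–CO2 bond are reinstated. The cut is made here so that the finished, acid-sensitive skeleton meets only a neutral reagent. Hydrogen over palladium removes every benzyl group, and acid 24 loses CO2 on warming. The demand is that exocyclic benzylic C–O bonds cleave faster than the ring C2–O1 bond.

23 to 22. The O4–Si bond is reinstated. The silyl ether is there only to keep O4 inert, and buffered fluoride removes it without acid, base or hydrogen. The demand is that the benzyl ester and the benzyl ethers are left alone.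

22 to 19 and 20. Two bonds of the C3 aryl ring are cut: the bond from the ring carbon attached to C3 to the ester-bearing carbon, and the bond from the CH between the two hydroxylated carbons to the hydroxylated carbon next to the ester. A ketone oxygen and a malonate carbonyl oxygen deliver exactly the meta relationship of the hydroxyls to each other and to C3. The gain is the loss of a whole arene; C3 keeps only a linear four-carbon ynone. The demand is conjugate addition at the alkyne carbon bound to C3, C-acylation in the ring closure, and survival of the C3 configuration in base.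

19 to 16 and 17. The bond between the alkyne carbon and the acetyl carbon is cut, so that the base-sensitive ynone is made last from a stable terminal alkyne. The demand is mono-acylation without exposing the free ynone to the acetylide.

16 to 13 and 14. The triple bond is cut back to the ester carbon, which becomes the internal alkyne carbon; the terminal carbon comes from 14. The gain is an ester, the natural product of carbenoid chemistry. The demand is a stop at the aldehyde level (15) and tolerance of an enolisable alpha-aryl aldehyde, which can only relax to trans.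

13 to 11. The C2–C3 bond is cut; this is the stereo-defining disconnection. C3 becomes a carbene carbon and C2 the benzylic CH2 of an ortho ether whose aryl group becomes the C2 aryl. The other ortho oxygen carries a silyl group with no hydrogen on the atom next to oxygen, so there is one site of insertion only. The demand is selection of one enantiotopic benzylic hydrogen by a chiral catalyst; the kinetic cis ester 12 is then epimerised at C3.

11 to 9 and 10. The C3a–C3 bond is cut to an aryl iodide and a diazo ester, keeping the diazo group. The demand is coupling at an iodide flanked by an alkoxy and a silyloxy group.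

9 to 8. The O4–Si bond is cut. The gain is a phenol that is already differentiated from its partner; the demand is only silylation next to iodine.

8 to 6 and 7. One ArO–CH2 bond is cut. This is the point where the symmetry of ring A is broken: one of two equivalent phenols receives the ether that later supplies C2 with its aryl group. The demand is mono-etherification, which rests on stoichiometry.

6 to 5. The C–I bond is cut. The carbon between the two resorcinol hydroxyls is the one iodinated under aqueous bicarbonate, and it is para to the side chain as ring A requires. The demand is selectivity for this carbon over the other ring positions and over the benzyl-protected ring.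

5 to 1 and 3. The bond between ring A and the benzylic CH2 of the chain is cut. The side-chain phenol arrives already benzylated in 1, so it never has to be told apart from the ring A phenols. The demand is anti-Markovnikov hydroboration by 2 and an sp2–sp3 coupling in the presence of two free phenols.

## Other disconnections considered

Alternative 1: The cut is the O1–C2 bond together with the aromaticity of ring A. The dihydrofuran is traced to spirocyclopropane dione A1, whose two substituted cyclopropane carbons are C2 and C3 and whose spiro carbon is C3a.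
- Forward step: Sc(OTf)3 activates the dione, the bond from the spiro carbon to the anisyl-bearing carbon breaks, and a dione oxygen captures the benzylic cation to give tetrahydrobenzofuranone A2. Dehydrogenation to phenol A3 and ether cleavage would follow.
- In favour: only the para-methoxyphenyl carbon can carry the cation, so oxygen ends on C2 by mechanism, and closure anti to the C3 aryl should give trans. The two ring A oxygens are told apart by the reaction itself, and the C3 aryl arrives ready-made. The step count is likely lower.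
- Against: all stereochemical information rests on the cyclopropane carbon that becomes C3, which calls for an enantioselective cyclopropanation of a 1,2-diaryl alkene by an acceptor/acceptor carbene equivalent, a weakly precedented task. Ring A must then be oxidised to the aromatic level in a molecule whose C2–H and C3–H are benzylic and whose dihydrofuran is one dehydrogenation from an achiral benzofuran. A3 still carries four methyl ethers that need a boron trihalide.
- Comparison: on regiocontrol the alternative equals the chosen plan. On step economy and on the differentiation of the ring A oxygens it is the better, since the chosen plan breaks that symmetry by a stoichiometry-controlled mono-etherification. On structure the chosen plan is safer, because ring A is aromatic from the start and no oxidation follows the creation of the stereocentres. On absolute stereocontrol and on the mildness of the last step the chosen plan is the stronger.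

Alternative 2: The cut removes C3a–C7a, C4–C5 and C6–C7, so ring A and the dihydrofuran form together from diyne A4 (ethynyl ether on the C2 oxygen, silyloxyalkyne on C3) and alkyne A5.
- Forward step: [Rh(cod)2]BF4 with a bisphosphine forms a rhodacycle from A4, A5 inserts, and reductive elimination gives silyl ether A6.
- In favour: it is the most convergent plan, with both rings and the side chain joined in one step. C2 and C3 are set beforehand in an open chain and are not touched by the metal. O1 and O4 come from different functional groups, so no symmetry has to be broken, and the C4 oxygen emerges as a silyl ether.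
- Against: the orientation in which A5 inserts decides between the 6- and the 5-substituted ring A, and only a modest steric and electronic bias steers it. A4 combines a secondary benzylic ethynyl ether, prone to hydrolysis and to retro-ene loss of ketene, with a silyl ynol ether, and both are awkward to make on a stereodefined diaryl alcohol. A5 can trimerise with itself. A6 again needs methyl ether cleavage.
- Comparison: on convergence and on the differentiation of the ring A oxygens the alternative is the better, and on early fixing of both stereocentres it is at least equal. The chosen plan is stronger on regiochemical certainty, since the ring A substituents come fixed in 3 and the resorcinol pattern is fixed by mechanism. It is also stronger on the robustness of intermediates and on the final deprotection. Total step counts are expected to be similar once A4 is included.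

Alternative 3: The cut removes three bonds of ring A but leaves the furan open: cyclobutenone A7 and siloxyalkyne A8, which carries C3 and C2, give phenol A9.
- Forward step: on heating, A7 opens to a vinylketene, which adds to A8 in a (2+2) fashion; four-electron ring opening, six-electron ring closure and tautomerisation give A9. Desilylation, closure of O1–C2 and ether cleavage would follow.
- In favour: the pericyclic sequence fixes the substitution pattern of ring A, no metal is needed, and the side chain is delivered in a small fragment.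
- Against: ring A is symmetric about the C3a–C6 axis, so the differentiation of its two oxygens buys nothing; which of them becomes O1 is decided only at ring closure. A8 must carry the C3 stereocentre next to an ynol ether through prolonged heating. The silyloxy carbon of A8 and A9 has the same spatial arrangement as C2 of the target, so a closure with inversion would give the cis isomer. Only an ionising closure under thermodynamic control gives trans, which means that centre need not have been set. At least three operations follow the key step, the last with a boron trihalide.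
- Comparison: on regiocontrol of ring A the alternative equals the chosen plan, and on convergence it is the better. The chosen plan is shorter after its key step, needs one catalytic asymmetric step and no acyclic stereodiad, and ends with a neutral deprotection.

Key step: step 9

Notation: BOB is the 4-(benzyloxy)benzyl group, CH2C6H4(4-OCH2C6H5). TIPS is the tri(propan-2-yl)silyl group.

Assumption: Rh2(PTTL)4, dirhodium tetrakis[N-phthaloyl-tert-leucinate], is used as the catalyst enantiomer that sets 2S.

Assumption: compounds 1, 3 and 7 are bought.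

Remark on descriptors: the trans compounds 13, 15, 16, 18, 19 and 21 to 25 are all 2S,3S. The cis ester 12 is 2S,3R, with C2 unchanged.

## Route

Step 1
Reactants: 1 1-(benzyloxy)-4-ethenylbenzene; 2 9-borabicyclo[3.3.1]nonane (9-BBN); 3 5-bromobenzene-1,3-diol
Product: 5 5-{2-[4-(benzyloxy)phenyl]ethyl}benzene-1,3-diol, via alkylborane 4 (not isolated)
Conditions: 2 (1.1 equiv), THF, 0 °C to rt; then 3, PdCl2(dppf) (3 mol%), K3PO4 (4 equiv), THF/H2O, 65 °C
Reagents that add atoms: none
Why: Hydroboration of the styrene with 9-BBN places boron on the terminal carbon, and the B-alkyl Suzuki–Miyaura coupling then transfers the primary alkyl group to the aryl bromide. The two phenols are carried as phenoxides, which is why the base is used in excess; the benzyl ether of the side chain is never exposed to hydrogen.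

Step 2
Reactants: 5 5-{2-[4-(benzyloxy)phenyl]ethyl}benzene-1,3-diol
Product: 6 5-{2-[4-(benzyloxy)phenyl]ethyl}-2-iodobenzene-1,3-diol
Conditions: I2 (1.0 equiv), NaHCO3, THF/H2O, 0 °C
Reagents that add atoms: iodine, I-I
Why: Electrophilic aromatic iodination; the resorcinol ring is far more nucleophilic than the benzyl-protected ring, and under aqueous bicarbonate resorcinol and its 5-alkyl homologues are iodinated at the carbon between the two hydroxyls, so one equivalent of iodine in the cold should react there only.

Step 3
Reactants: 6 5-{2-[4-(benzyloxy)phenyl]ethyl}-2-iodobenzene-1,3-diol; 7 1-(benzyloxy)-4-(chloromethyl)benzene (BOB chloride)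
Product: 8 3-(BOB-oxy)-5-{2-[4-(benzyloxy)phenyl]ethyl}-2-iodophenol
Conditions: 6 (1.5 equiv, the excess recovered), 7 (1.0 equiv), K2CO3 (1.0 equiv), NaI (cat.), acetone, 50 °C
Reagents that add atoms: none
Why: Williamson ether synthesis of one of two equivalent phenoxides with a reactive benzylic chloride; the diol is kept in excess so that the mono-ether dominates, and it should separate easily from the more polar diol and the less polar bis-ether. C-alkylation of the resorcinol is blocked at its most nucleophilic carbon by iodine.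

Step 4
Reactants: 8 3-(BOB-oxy)-5-{2-[4-(benzyloxy)phenyl]ethyl}-2-iodophenol
Product: 9 [3-(BOB-oxy)-5-{2-[4-(benzyloxy)phenyl]ethyl}-2-iodophenoxy]tri(propan-2-yl)silane
Conditions: TIPSCl (1.2 equiv), imidazole, DMF, rt
Reagents that add atoms: chlorotri(propan-2-yl)silane, CC(C)[Si](Cl)(C(C)C)C(C)C
Why: Silylation of the remaining phenol; the silyl ether has no C–H bond on the atom next to oxygen, so this oxygen stays out of the later carbenoid reaction, and a TIPS aryl ether tolerates the carbonate, hydride and organolithium steps that follow.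

Step 5
Reactants: 9 [3-(BOB-oxy)-5-{2-[4-(benzyloxy)phenyl]ethyl}-2-iodophenoxy]tri(propan-2-yl)silane; 10 ethyl diazoacetate
Product: 11 ethyl 2-diazo-2-[2-(BOB-oxy)-4-{2-[4-(benzyloxy)phenyl]ethyl}-6-(TIPS-oxy)phenyl]acetate
Conditions: Pd(PPh3)4 (5 mol%), Ag2CO3 (0.5 equiv), Et3N, toluene, rt
Reagents that add atoms: none
Why: Palladium-catalysed cross-coupling of an aryl iodide with a diazoacetate that keeps the diazo group: oxidative addition to zerovalent palladium, Ag2CO3-assisted transfer of the deprotonated diazoacetate and reductive elimination, all at room temperature.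

Step 6
Reactants: 11 ethyl 2-diazo-2-[2-(BOB-oxy)-4-{2-[4-(benzyloxy)phenyl]ethyl}-6-(TIPS-oxy)phenyl]acetate
Product: 13 ethyl (2S,3S)-2-[4-(benzyloxy)phenyl]-6-{2-[4-(benzyloxy)phenyl]ethyl}-4-(TIPS-oxy)-2,3-dihydro-1-benzofuran-3-carboxylate (trans), via cis ester 12 (not isolated)
Conditions: Rh2(PTTL)4 (1 mol%, the enantiomer selected to set 2S), toluene, −60 °C to 0 °C; then KOt-Bu (0.2 equiv), t-BuOH/THF, 0 °C
Reagents that add atoms: none
Why: Enantioselective intramolecular rhodium-carbenoid C–H insertion into the benzylic ether C–H bond forms C2–C3 and the dihydrofuran; the chiral carboxylate ligands choose one enantiotopic hydrogen and so set C2 (S), the kinetic product being cis ester 12, and the silyl ether on the other ortho oxygen offers no competing site. The hindered tert-butoxide then epimerises the enolisable C3 to the trans ester (3S) under the control of C2, which it cannot touch, and should spare both the ester and the silyl ether.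

Step 7
Reactants: 13 ethyl (2S,3S)-2-[4-(benzyloxy)phenyl]-6-{2-[4-(benzyloxy)phenyl]ethyl}-4-(TIPS-oxy)-2,3-dihydro-1-benzofuran-3-carboxylate; 14 dimethyl (1-diazo-2-oxopropyl)phosphonate
Product: 16 {[(2S,3S)-2-[4-(benzyloxy)phenyl]-6-{2-[4-(benzyloxy)phenyl]ethyl}-3-ethynyl-2,3-dihydro-1-benzofuran-4-yl]oxy}tri(propan-2-yl)silane, via aldehyde 15 (not isolated)
Conditions: i-Bu2AlH (1.2 equiv), CH2Cl2, −78 °C; then MeOH, K2CO3, 14, −78 °C to rt
Reagents that add atoms: none
Why: Partial reduction of the ester to its aluminium hemiacetal followed in the same flask by Ohira–Bestmann homologation, a known one-pot conversion of esters into terminal alkynes; the sensitive alpha-aryl aldehyde 15 is never isolated. Any enolisation of 15 under carbonate returns the trans isomer because C2 is fixed.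

Step 8
Reactants: 16 {[(2S,3S)-2-[4-(benzyloxy)phenyl]-6-{2-[4-(benzyloxy)phenyl]ethyl}-3-ethynyl-2,3-dihydro-1-benzofuran-4-yl]oxy}tri(propan-2-yl)silane; 17 N-methoxy-N-methylacetamide
Product: 19 4-[(2S,3S)-2-[4-(benzyloxy)phenyl]-6-{2-[4-(benzyloxy)phenyl]ethyl}-4-(TIPS-oxy)-2,3-dihydro-1-benzofuran-3-yl]but-3-yn-2-one, via lithium acetylide 18 (not isolated)
Conditions: n-BuLi (1.05 equiv), THF, −78 °C; then 17, −78 °C to 0 °C; aq. NH4Cl
Reagents that add atoms: none
Why: Weinreb ketone synthesis with an acetylide; the alkyne C–H is by far the most acidic site, and the chelated tetrahedral adduct releases the ynone only on quench, so the ynone never meets the acetylide base.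

Step 9
Reactants: 19 4-[(2S,3S)-2-[4-(benzyloxy)phenyl]-6-{2-[4-(benzyloxy)phenyl]ethyl}-4-(TIPS-oxy)-2,3-dihydro-1-benzofuran-3-yl]but-3-yn-2-one; 20 dibenzyl propanedioate (dibenzyl malonate)
Product: 22 benzyl 2,4-dihydroxy-6-[(2S,3S)-2-[4-(benzyloxy)phenyl]-6-{2-[4-(benzyloxy)phenyl]ethyl}-4-(TIPS-oxy)-2,3-dihydro-1-benzofuran-3-yl]benzoate, via Michael adduct 21 (not isolated)
Conditions: 20 (2.2 equiv), NaH (2.0 equiv), THF, 0 °C; add 19, 0 °C to rt; then 65 °C; AcOH quench
Reagents that add atoms: none
Why: The sodium enolate of 20 adds in conjugate fashion to the ynone carbon bound to C3 (Michael addition) and gives adduct 21 as a delocalised anion in which the E and Z enone isomers interconvert through the dienolate. In the Z isomer the methyl ketone enolate attacks one benzyl ester carbonyl (Claisen condensation, 6-(enolendo)-exo-trig closure), benzyl oxide leaves, and the cyclohexadienone tautomerises at once to the aromatic 2,4-dihydroxybenzoate, so two ring bonds and the whole C3 aryl ring form in one flask. The closest known reaction type is the classical synthesis of orsellinate and olivetolate esters from malonates and alkynyl methyl ketones. No stereocentre is created; C2 is inert, and C3 is held trans by the C2 aryl group should it planarise transiently through the propargyl–allenyl manifold. Three selectivities are needed: 1,4- over 1,2-addition, secured by the soft stabilised carbanion and the polarisation of the ynone; C- over O-acylation, secured because a 2-pyranone formed by lactonisation is reopened by alkoxide while aromatisation to the phenoxide is irreversible; and addition faster than deprotonation at C3, secured by keeping 20 in excess over NaH so that no base stronger than the malonate anion is present at the start. The benzyl oxide that is expelled is consumed at once by the acidic resorcylate, which should spare the silyl ether at O4. The surviving ester is benzyl so that it leaves in the final hydrogenolysis.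

Step 10
Reactants: 22 benzyl 2,4-dihydroxy-6-[(2S,3S)-2-[4-(benzyloxy)phenyl]-6-{2-[4-(benzyloxy)phenyl]ethyl}-4-(TIPS-oxy)-2,3-dihydro-1-benzofuran-3-yl]benzoate
Product: 23 benzyl 2,4-dihydroxy-6-[(2S,3S)-2-[4-(benzyloxy)phenyl]-6-{2-[4-(benzyloxy)phenyl]ethyl}-4-hydroxy-2,3-dihydro-1-benzofuran-3-yl]benzoate
Conditions: n-Bu4NF (1.2 equiv), AcOH (1.2 equiv), THF, 0 °C
Reagents that add atoms: none
Why: Fluoride-induced cleavage of an aryl silyl ether, driven by the strength of the Si–F bond; buffering with acetic acid keeps the medium near neutral, so the benzyl ester, the benzyl ethers and both stereocentres are not touched.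

Step 11
Reactants: 23 benzyl 2,4-dihydroxy-6-[(2S,3S)-2-[4-(benzyloxy)phenyl]-6-{2-[4-(benzyloxy)phenyl]ethyl}-4-hydroxy-2,3-dihydro-1-benzofuran-3-yl]benzoate
Product: 25 5-{(2S,3S)-4-hydroxy-2-(4-hydroxyphenyl)-6-[2-(4-hydroxyphenyl)ethyl]-2,3-dihydro-1-benzofuran-3-yl}benzene-1,3-diol, via resorcylic acid 24 (not isolated)
Conditions: H2 (1 atm), Pd/C (10% palladium on carbon), THF/MeOH, rt; filter; then degassed dioxane/H2O, 90 °C
Reagents that add atoms: none
Why: Hydrogenolysis cleaves the two aryl benzyl ethers and the benzyl ester, exocyclic benzylic C–O bonds being cleaved much faster than the ring C2–O1 bond, as in the debenzylation of benzylated flavan-3-ols. The freed beta-resorcylic acid 24, with hydroxyls ortho and para to the carboxyl, decarboxylates on warming by ipso protonation (reverse Kolbe–Schmitt), as orsellinic-type acids do; no stereocentre is involved.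

## Compound list

1 | 1-(benzyloxy)-4-ethenylbenzene | C=Cc1ccc(OCc2ccccc2)cc1 | starting material
2 | 9-borabicyclo[3.3.1]nonane | B1C2CCCC1CCC2 | starting material
3 | 5-bromobenzene-1,3-diol | Oc1cc(O)cc(Br)c1 | starting material
4 | 9-{2-[4-(benzyloxy)phenyl]ethyl}-9-borabicyclo[3.3.1]nonane (formed in the flask in step 1) | C(Cc1ccc(OCc2ccccc2)cc1)B1C2CCCC1CCC2 | intermediate
5 | 5-{2-[4-(benzyloxy)phenyl]ethyl}benzene-1,3-diol | Oc1cc(O)cc(CCc2ccc(OCc3ccccc3)cc2)c1 | intermediate
6 | 5-{2-[4-(benzyloxy)phenyl]ethyl}-2-iodobenzene-1,3-diol | Oc1cc(CCc2ccc(OCc3ccccc3)cc2)cc(O)c1I | intermediate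
7 | 1-(benzyloxy)-4-(chloromethyl)benzene | ClCc1ccc(OCc2ccccc2)cc1 | starting material
8 | 3-{[4-(benzyloxy)phenyl]methoxy}-5-{2-[4-(benzyloxy)phenyl]ethyl}-2-iodophenol | Oc1cc(CCc2ccc(OCc3ccccc3)cc2)cc(OCc2ccc(OCc3ccccc3)cc2)c1I | intermediate
9 | (3-{[4-(benzyloxy)phenyl]methoxy}-5-{2-[4-(benzyloxy)phenyl]ethyl}-2-iodophenoxy)tri(propan-2-yl)silane | CC(C)[Si](C(C)C)(C(C)C)Oc1cc(CCc2ccc(OCc3ccccc3)cc2)cc(OCc2ccc(OCc3ccccc3)cc2)c1I | intermediate
10 | ethyl diazoacetate | CCOC(=O)C=[N+]=[N-] | starting material
11 | ethyl 2-diazo-2-(2-{[4-(benzyloxy)phenyl]methoxy}-4-{2-[4-(benzyloxy)phenyl]ethyl}-6-{[tri(propan-2-yl)silyl]oxy}phenyl)acetate | CCOC(=O)C(=[N+]=[N-])c1c(OCc2ccc(OCc3ccccc3)cc2)cc(CCc2ccc(OCc3ccccc3)cc2)cc1O[Si](C(C)C)(C(C)C)C(C)C | intermediate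
12 | ethyl (2S,3R)-2-[4-(benzyloxy)phenyl]-6-{2-[4-(benzyloxy)phenyl]ethyl}-4-{[tri(propan-2-yl)silyl]oxy}-2,3-dihydro-1-benzofuran-3-carboxylate (cis; formed in the flask in step 6) | c1ccccc1COc1ccc(CCc2cc(O[Si](C(C)C)(C(C)C)C(C)C)c3c(c2)O[C@H](c2ccc(OCc4ccccc4)cc2)[C@@H]3C(=O)OCC)cc1 | intermediate
13 | ethyl (2S,3S)-2-[4-(benzyloxy)phenyl]-6-{2-[4-(benzyloxy)phenyl]ethyl}-4-{[tri(propan-2-yl)silyl]oxy}-2,3-dihydro-1-benzofuran-3-carboxylate (trans) | c1ccccc1COc1ccc(CCc2cc(O[Si](C(C)C)(C(C)C)C(C)C)c3c(c2)O[C@H](c2ccc(OCc4ccccc4)cc2)[C@H]3C(=O)OCC)cc1 | intermediate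
14 | dimethyl (1-diazo-2-oxopropyl)phosphonate | COP(=O)(OC)C(=[N+]=[N-])C(C)=O | starting material
15 | (2S,3S)-2-[4-(benzyloxy)phenyl]-6-{2-[4-(benzyloxy)phenyl]ethyl}-4-{[tri(propan-2-yl)silyl]oxy}-2,3-dihydro-1-benzofuran-3-carbaldehyde (formed in the flask in step 7) | c1ccccc1COc1ccc(CCc2cc(O[Si](C(C)C)(C(C)C)C(C)C)c3c(c2)O[C@H](c2ccc(OCc4ccccc4)cc2)[C@H]3C=O)cc1 | intermediate
16 | {[(2S,3S)-2-[4-(benzyloxy)phenyl]-6-{2-[4-(benzyloxy)phenyl]ethyl}-3-ethynyl-2,3-dihydro-1-benzofuran-4-yl]oxy}tri(propan-2-yl)silane | c1ccccc1COc1ccc(CCc2cc(O[Si](C(C)C)(C(C)C)C(C)C)c3c(c2)O[C@H](c2ccc(OCc4ccccc4)cc2)[C@H]3C#C)cc1 | intermediate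
17 | N-methoxy-N-methylacetamide | CON(C)C(C)=O | starting material
18 | lithium acetylide of 16, {[(2S,3S)-2-[4-(benzyloxy)phenyl]-6-{2-[4-(benzyloxy)phenyl]ethyl}-4-{[tri(propan-2-yl)silyl]oxy}-2,3-dihydro-1-benzofuran-3-yl]ethynyl}lithium (formed in the flask in step 8) | c1ccccc1COc1ccc(CCc2cc(O[Si](C(C)C)(C(C)C)C(C)C)c3c(c2)O[C@H](c2ccc(OCc4ccccc4)cc2)[C@H]3C#C[Li])cc1 | intermediate
19 | 4-[(2S,3S)-2-[4-(benzyloxy)phenyl]-6-{2-[4-(benzyloxy)phenyl]ethyl}-4-{[tri(propan-2-yl)silyl]oxy}-2,3-dihydro-1-benzofuran-3-yl]but-3-yn-2-one | c1ccccc1COc1ccc(CCc2cc(O[Si](C(C)C)(C(C)C)C(C)C)c3c(c2)O[C@H](c2ccc(OCc4ccccc4)cc2)[C@H]3C#CC(C)=O)cc1 | intermediate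
20 | dibenzyl propanedioate | O=C(CC(=O)OCc1ccccc1)OCc1ccccc1 | starting material
21 | dibenzyl 2-{(1Z)-1-[(2S,3S)-2-[4-(benzyloxy)phenyl]-6-{2-[4-(benzyloxy)phenyl]ethyl}-4-{[tri(propan-2-yl)silyl]oxy}-2,3-dihydro-1-benzofuran-3-yl]-3-oxobut-1-en-1-yl}propanedioate (formed in the flask in step 9) | c1ccccc1COc1ccc(CCc2cc(O[Si](C(C)C)(C(C)C)C(C)C)c3c(c2)O[C@H](c2ccc(OCc4ccccc4)cc2)[C@H]3/C(=C/C(C)=O)C(C(=O)OCc2ccccc2)C(=O)OCc2ccccc2)cc1 | intermediate
22 | benzyl 2,4-dihydroxy-6-[(2S,3S)-2-[4-(benzyloxy)phenyl]-6-{2-[4-(benzyloxy)phenyl]ethyl}-4-{[tri(propan-2-yl)silyl]oxy}-2,3-dihydro-1-benzofuran-3-yl]benzoate | c1ccccc1COc1ccc(CCc2cc(O[Si](C(C)C)(C(C)C)C(C)C)c3c(c2)O[C@H](c2ccc(OCc4ccccc4)cc2)[C@H]3c2cc(O)cc(O)c2C(=O)OCc2ccccc2)cc1 | intermediate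
23 | benzyl 2,4-dihydroxy-6-[(2S,3S)-2-[4-(benzyloxy)phenyl]-6-{2-[4-(benzyloxy)phenyl]ethyl}-4-hydroxy-2,3-dihydro-1-benzofuran-3-yl]benzoate | c1ccccc1COc1ccc(CCc2cc(O)c3c(c2)O[C@H](c2ccc(OCc4ccccc4)cc2)[C@H]3c2cc(O)cc(O)c2C(=O)OCc2ccccc2)cc1 | intermediate
24 | 2,4-dihydroxy-6-{(2S,3S)-4-hydroxy-2-(4-hydroxyphenyl)-6-[2-(4-hydroxyphenyl)ethyl]-2,3-dihydro-1-benzofuran-3-yl}benzoic acid (formed in the flask in step 11) | Oc1ccc(CCc2cc(O)c3c(c2)O[C@H](c2ccc(O)cc2)[C@H]3c2cc(O)cc(O)c2C(O)=O)cc1 | intermediate
25 | 5-{(2S,3S)-4-hydroxy-2-(4-hydroxyphenyl)-6-[2-(4-hydroxyphenyl)ethyl]-2,3-dihydro-1-benzofuran-3-yl}benzene-1,3-diol | Oc1ccc(CCc2cc(O)c3c(c2)O[C@H](c2ccc(O)cc2)[C@H]3c2cc(O)cc(O)c2)cc1 | target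

## Step count and least certain steps

Total step count: 11. Longest linear sequence: 11 steps (1 to 25); all other inputs are purchased.

Step 9 (key step). Deprotonation at C3 may compete with conjugate addition, leading to propargyl–allenyl isomerisation and erosion of the C3 configuration. Lactonisation to a pyranone may fail to revert. Addition may be slowed by shielding from the silyl ether at O4 and the C2 aryl group. The fallback sets out from 13 and comes back at 22.
- Reduction of 13 with i-Bu2AlH at −78 °C and aqueous work-up would give aldehyde 15 in isolated form.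
- Wittig olefination with 1-(triphenylphosphoranylidene)propan-2-one in warm toluene should give (E)-4-[(2S,3S)-2-[4-(benzyloxy)phenyl]-6-{2-[4-(benzyloxy)phenyl]ethyl}-4-(TIPS-oxy)-2,3-dihydro-1-benzofuran-3-yl]but-3-en-2-one F1.
- Sodium dibenzyl malonate from 20 would add to the enone and close by Claisen condensation to the dihydroresorcylate, benzyl 2-hydroxy-4-oxo-6-[(2S,3S)-2-[4-(benzyloxy)phenyl]-6-{2-[4-(benzyloxy)phenyl]ethyl}-4-(TIPS-oxy)-2,3-dihydro-1-benzofuran-3-yl]cyclohex-2-ene-1-carboxylate F2.
- Bromination at the doubly activated ring carbon with one equivalent of pyridinium tribromide and loss of HBr would aromatise F2 to 22.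

Step 3. Nothing but stoichiometry distinguishes the two phenols, so over-alkylation to the bis-ether and incomplete conversion may erode the amount of mono-ether; the reactive benzylic chloride may also alkylate ring carbon. The fallback sets out from 6 and comes back at 9.
- Silylation of both phenols with TIPSOTf and 2,6-lutidine in CH2Cl2 should give [(5-{2-[4-(benzyloxy)phenyl]ethyl}-2-iodo-1,3-phenylene)bis(oxy)]bis[tri(propan-2-yl)silane] F3.
- One equivalent of LiOH in THF/H2O should remove a single silyl group, because the phenoxide formed makes the second aryloxide a much poorer leaving group, and give 5-{2-[4-(benzyloxy)phenyl]ethyl}-2-iodo-3-(TIPS-oxy)phenol F4.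
- Alkylation of F4 with 7 and K2CO3 in acetone would give 9.

Step 5. Oxidative addition and transfer at the iodide flanked by an alkoxy and a bulky silyloxy group may be slow, so that 10 decomposes by carbene dimerisation faster than it couples. The fallback sets out from 9 and comes back at 11.
- Coupling of 9 with the Reformatsky reagent BrZnCH2CO2Et under Pd(dba)2/P(t-Bu)3 in THF should give ethyl 2-[2-(BOB-oxy)-4-{2-[4-(benzyloxy)phenyl]ethyl}-6-(TIPS-oxy)phenyl]acetate F5.
- Regitz diazo transfer with 4-acetamidobenzenesulfonyl azide and DBU in MeCN would convert F5 into 11.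

Step 6. Discrimination of the enantiotopic benzylic hydrogens may be poor, because the second ortho substituent twists the aryl group out of the carbene plane and the very electron-rich C–H bond reacts with hydride-transfer character. The fallback sets out from 11 and comes back at 13.
- Insertion with achiral Rh2(OAc)4 in CH2Cl2 followed by KOt-Bu in t-BuOH/THF should give the racemic trans ester, ethyl rac-(2S,3S)-2-[4-(benzyloxy)phenyl]-6-{2-[4-(benzyloxy)phenyl]ethyl}-4-(TIPS-oxy)-2,3-dihydro-1-benzofuran-3-carboxylate F6.
- Resolution of F6 by preparative chromatography on a chiral stationary phase would deliver 13.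

Step 1. Oxidative addition into the electron-rich bromide, carried as a bis-phenoxide, may be slow, so that protodeboronation or beta-hydride elimination of the alkylborane takes over. The fallback sets out from 1 and 3 and comes back at 5.
- Heck coupling of 1 with 3 under Pd(OAc)2, P(o-tol)3 and Et3N in DMF at 100 °C should give (E)-5-{2-[4-(benzyloxy)phenyl]ethenyl}benzene-1,3-diol F7.
- Homogeneous hydrogenation of F7 with H2 and RhCl(PPh3)3 in benzene/EtOH would reduce the stilbene double bond without touching the benzyl ether and give 5.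

Step 11. Hydrogenolysis of the ring C2–O1 bond may compete with removal of the last benzyl ether, and the polyphenol may oxidise during the thermal decarboxylation. The fallback sets out from 23 and comes back at 25.
- Saponification with KOH in DMSO/H2O should give 2,4-dihydroxy-6-[(2S,3S)-2-[4-(benzyloxy)phenyl]-6-{2-[4-(benzyloxy)phenyl]ethyl}-4-hydroxy-2,3-dihydro-1-benzofuran-3-yl]benzoic acid F8.
- On neutralisation with NaH2PO4 and warming, F8 should lose CO2 to give 5-[(2S,3S)-2-[4-(benzyloxy)phenyl]-6-{2-[4-(benzyloxy)phenyl]ethyl}-4-hydroxy-2,3-dihydro-1-benzofuran-3-yl]benzene-1,3-diol F9.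
- Non-reductive debenzylation of F9 with BCl3 and pentamethylbenzene in CH2Cl2 at −78 °C would give 25.

## Further compounds

F1 | step 9 | (E)-4-[(2S,3S)-2-[4-(benzyloxy)phenyl]-6-{2-[4-(benzyloxy)phenyl]ethyl}-4-{[tri(propan-2-yl)silyl]oxy}-2,3-dihydro-1-benzofuran-3-yl]but-3-en-2-one | c1ccccc1COc1ccc(CCc2cc(O[Si](C(C)C)(C(C)C)C(C)C)c3c(c2)O[C@H](c2ccc(OCc4ccccc4)cc2)[C@H]3/C=C/C(C)=O)cc1
F2 | step 9 | benzyl 2-hydroxy-4-oxo-6-[(2S,3S)-2-[4-(benzyloxy)phenyl]-6-{2-[4-(benzyloxy)phenyl]ethyl}-4-{[tri(propan-2-yl)silyl]oxy}-2,3-dihydro-1-benzofuran-3-yl]cyclohex-2-ene-1-carboxylate (mixture of isomers at the new ring carbons) | c1ccccc1COc1ccc(CCc2cc(O[Si](C(C)C)(C(C)C)C(C)C)c3c(c2)O[C@H](c2ccc(OCc4ccccc4)cc2)[C@H]3C2CC(=O)C=C(O)C2C(=O)OCc2ccccc2)cc1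
F3 | step 3 | [(5-{2-[4-(benzyloxy)phenyl]ethyl}-2-iodo-1,3-phenylene)bis(oxy)]bis[tri(propan-2-yl)silane] | CC(C)[Si](C(C)C)(C(C)C)Oc1cc(CCc2ccc(OCc3ccccc3)cc2)cc(O[Si](C(C)C)(C(C)C)C(C)C)c1I
F4 | step 3 | 5-{2-[4-(benzyloxy)phenyl]ethyl}-2-iodo-3-{[tri(propan-2-yl)silyl]oxy}phenol | CC(C)[Si](C(C)C)(C(C)C)Oc1cc(CCc2ccc(OCc3ccccc3)cc2)cc(O)c1I
F5 | step 5 | ethyl 2-(2-{[4-(benzyloxy)phenyl]methoxy}-4-{2-[4-(benzyloxy)phenyl]ethyl}-6-{[tri(propan-2-yl)silyl]oxy}phenyl)acetate | CCOC(=O)Cc1c(OCc2ccc(OCc3ccccc3)cc2)cc(CCc2ccc(OCc3ccccc3)cc2)cc1O[Si](C(C)C)(C(C)C)C(C)C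
F6 | step 6 | ethyl rac-(2S,3S)-2-[4-(benzyloxy)phenyl]-6-{2-[4-(benzyloxy)phenyl]ethyl}-4-{[tri(propan-2-yl)silyl]oxy}-2,3-dihydro-1-benzofuran-3-carboxylate (racemic trans ester, both enantiomers shown) | c1ccccc1COc1ccc(CCc2cc(O[Si](C(C)C)(C(C)C)C(C)C)c3c(c2)O[C@H](c2ccc(OCc4ccccc4)cc2)[C@H]3C(=O)OCC)cc1.c1ccccc1COc1ccc(CCc2cc(O[Si](C(C)C)(C(C)C)C(C)C)c3c(c2)O[C@@H](c2ccc(OCc4ccccc4)cc2)[C@@H]3C(=O)OCC)cc1
F7 | step 1 | (E)-5-{2-[4-(benzyloxy)phenyl]ethenyl}benzene-1,3-diol | Oc1cc(O)cc(/C=C/c2ccc(OCc3ccccc3)cc2)c1
F8 | step 11 | 2,4-dihydroxy-6-[(2S,3S)-2-[4-(benzyloxy)phenyl]-6-{2-[4-(benzyloxy)phenyl]ethyl}-4-hydroxy-2,3-dihydro-1-benzofuran-3-yl]benzoic acid | c1ccccc1COc1ccc(CCc2cc(O)c3c(c2)O[C@H](c2ccc(OCc4ccccc4)cc2)[C@H]3c2cc(O)cc(O)c2C(O)=O)cc1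
F9 | step 11 | 5-[(2S,3S)-2-[4-(benzyloxy)phenyl]-6-{2-[4-(benzyloxy)phenyl]ethyl}-4-hydroxy-2,3-dihydro-1-benzofuran-3-yl]benzene-1,3-diol | c1ccccc1COc1ccc(CCc2cc(O)c3c(c2)O[C@H](c2ccc(OCc4ccccc4)cc2)[C@H]3c2cc(O)cc(O)c2)cc1
A1 | alternative 1 | (1S,2S)-1-(3,5-dimethoxyphenyl)-2-(4-methoxyphenyl)-6-[2-(4-methoxyphenyl)ethyl]spiro[2.5]octane-4,8-dione (trans cyclopropane) | COc1ccc(CCC2CC(=O)C3(C(=O)C2)[C@H](c2ccc(OC)cc2)[C@H]3c2cc(OC)cc(OC)c2)cc1
A2 | alternative 1 | (2S,3S)-3-(3,5-dimethoxyphenyl)-2-(4-methoxyphenyl)-6-[2-(4-methoxyphenyl)ethyl]-3,5,6,7-tetrahydro-1-benzofuran-4(2H)-one (both C6 epimers) | COc1ccc(CCC2CC(=O)C3=C(C2)O[C@H](c2ccc(OC)cc2)[C@H]3c2cc(OC)cc(OC)c2)cc1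
A3 | alternative 1 | (2S,3S)-3-(3,5-dimethoxyphenyl)-2-(4-methoxyphenyl)-6-[2-(4-methoxyphenyl)ethyl]-2,3-dihydro-1-benzofuran-4-ol | COc1ccc(CCc2cc(O)c3c(c2)O[C@H](c2ccc(OC)cc2)[C@H]3c2cc(OC)cc(OC)c2)cc1
A4 | alternative 2 | triisopropyl{[(3S,4S)-3-(3,5-dimethoxyphenyl)-4-(ethynyloxy)-4-(4-methoxyphenyl)but-1-yn-1-yl]oxy}silane | C#CO[C@H](c1ccc(OC)cc1)[C@H](C#CO[Si](C(C)C)(C(C)C)C(C)C)c1cc(OC)cc(OC)c1
A5 | alternative 2 | 1-(but-3-yn-1-yl)-4-methoxybenzene | C#CCCc1ccc(OC)cc1
A6 | alternative 2 | (2S,3S)-3-(3,5-dimethoxyphenyl)-2-(4-methoxyphenyl)-6-[2-(4-methoxyphenyl)ethyl]-4-(triisopropylsilyloxy)-2,3-dihydro-1-benzofuran | COc1ccc(CCc2cc(O[Si](C(C)C)(C(C)C)C(C)C)c3c(c2)O[C@H](c2ccc(OC)cc2)[C@H]3c2cc(OC)cc(OC)c2)cc1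
A7 | alternative 3 | 3-[2-(4-methoxyphenyl)ethyl]cyclobut-2-en-1-one | O=C1C=C(CCc2ccc(OC)cc2)C1
A8 | alternative 3 | tert-butyl{[2-(3,5-dimethoxyphenyl)-1-(4-methoxyphenyl)-4-(triisopropylsilyloxy)but-3-yn-1-yl]oxy}dimethylsilane (anti, both centres arranged as C2 and C3 of the target) | CC(C)[Si](C(C)C)(C(C)C)OC#C[C@H](c1cc(OC)cc(OC)c1)[C@H](O[Si](C)(C)C(C)(C)C)c1ccc(OC)cc1
A9 | alternative 3 | 2-[anti-2-(tert-butyldimethylsilyloxy)-1-(3,5-dimethoxyphenyl)-2-(4-methoxyphenyl)ethyl]-5-[2-(4-methoxyphenyl)ethyl]-3-(triisopropylsilyloxy)phenol | COc1ccc(CCc2cc(O)c([C@H](c3cc(OC)cc(OC)c3)[C@H](O[Si](C)(C)C(C)(C)C)c3ccc(OC)cc3)c(O[Si](C(C)C)(C(C)C)C(C)C)c2)cc1
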